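Two questions stand on this flask, and the first can be answered by counting half-lives of one slow drain.

    substrate ⇌ product (K1 = 0.61, k1 = 1.15 s⁻¹)
    crystals ⇌ product, rate k2*(cs2 - [product]) while solid is left; crystals form when [product] > cs2 (cs2 = 27 mM, k2 = 0.277 s⁻¹)

substrate 2.0 M; time 15 s

1. amount of product and crystals together at 15 s, in percent of the substrate charged
2. concentration of product in solution at 15 s, in percent of saturation

- what is said of product includes crystals
- crystals is a solid; its amount is given per volume of the solution
- run time (flask): 15 s

Let s be substrate and p dissolved product, with K = 0.61, k = 1.15 s⁻¹ the forward constant of the first step, d = 0.277 s⁻¹ the coefficient of the second and c = 27 mM the solubility. The first step relaxes with a half-life of 0.228 s, short against 15 s, so you may treat s and p as one pool draining into crystals, and the drain stops at p = c, where s stands at the floor f = c/K = 0.0443 M.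

You have two ways to the drain constant λ. If p stays at K times s (the usual pre-equilibrium), λ = dK/(1+K) = 0.105 s⁻¹. The linear pair of equations instead gives the smaller root of the quadratic whose roots sum to T = k + k/K + d = 3.31 s⁻¹ and multiply to kd, so λ = 0.0991 s⁻¹. They part, and the first one cheats: p must trail s to feed the drain, so the excesses stand in the ratio K(1 − λ/k) = 0.557, a small lag as λ is smaller than k.

Keep the root, and with it the drain half-life h, the natural logarithm of two over λ, the time in which the substrate above its floor halves: 6.99 s. Your time holds 2.15 of these, leaving a fraction 0.226. The pool excess is E = 1.93 M, and giving s the share that this lagging ratio allows, one over one plus 0.557, makes 1.24 M, so my reckoning gives y = 83.8 % and stops there.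

The forecast says 83.3 % and 697 %, holding that “The fast mode dies quickly”. Its slow mode has amplitude 1.278 M in s against my 1.24 M, and my y stands 0.50 percentage points above its figure.

The simulation gives 83.3 % and 697 %. In this flask the relaxation at 0.228 s is short against h = 6.99 s, and from 7.50 s to 15.0 s the substrate above f shrinks by a factor 2.10, where the half-lives counted in that time give 2.10. The neighbouring flask charged with 1.2 M shares every constant in h, so scaling this flask's excess at 15.0 s to that charge gives 17.8 % of substrate, and that neighbouring flask holds 17.8 %.

The numbers were chosen freely; what happens was integrated by code.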